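Its constants were set for the occasion; the flask was simulated.

Slowness in this flask is a matter of waiting, so we time the waits of one catalyst on its way round.

starting material 10 mM; gas 0.43 mM (held); free catalyst 29 µM

    starting material + free catalyst ⇌ catalyst intermediate A (K1 = 57 M⁻¹, k1 = 21000 M⁻¹ s⁻¹)
    coupling partner + catalyst intermediate A → catalyst intermediate B (k2 = 6.8 × 10⁵ M⁻¹ s⁻¹)
    catalyst intermediate B → free catalyst + product (k3 = 40 s⁻¹)
    starting material + catalyst intermediate B ⇌ idle complex, settled at all times (K4 = 140 M⁻¹)
    gas ⇌ coupling partner, rate k5*(csat - [coupling partner]) (k5 = 12 s⁻¹, csat = 0.43 mM)

- factor on the rate of making product when 30% of the starting material are converted if free catalyst is charged twice over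
- factor on the rate when 30% of the starting material are converted if free catalyst is charged at 150 µM instead

Take the moment of 30% conversion, with 7.00 mM of starting material left. Free catalyst is caught after 6.80 ms. Catalyst intermediate A then stands at a fork: with the partner at saturation it goes on with a chance of 44.2%, otherwise it falls back and the wait begins again. Catalyst intermediate B leaves in 25.0 ms, but spells as idle complex stretch that to 49.5 ms, the longest wait of the round and the nearest thing here to a rate-limiting step. Adding the waits, repeats at the fork counted, gives the round time, the mean time one catalyst takes per product: 68.3 ms. Of this, 12.0 ms grows in inverse proportion to the partner. The rate is catalyst over round time, 0.425 mM s⁻¹ for the flask as charged.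

Two extremes bracket the answer. With instant transfer the round time stays put, and the factors are 2 and 5.17. With transfer as the bottleneck, the rate sits at the ceiling of 5.16 mM s⁻¹ and the factor is one. Our flasks lie between, nearer the first, since the rate reckoned so, 0.425 mM s⁻¹ as charged and 2.20 mM s⁻¹ at 150 µM, is less than that ceiling. The partner falls short of saturation by the rate's share of the ceiling. Correcting for this, the round time is 69.4 ms as charged, 70.7 ms for the double charge, and, after two passes, 75.5 ms at 150 µM. Our factors are 1.96 and 4.75.

The forecast gives 1.97 and 4.74, holding that “the rate scales nearly in proportion to catalyst”.

The simulation gives 1.97 and 4.75. In the flask as charged, the rate of making product at 7.40 s is 0.418 mM s⁻¹. We now run the round time forward in that flask to 1.50 mM of starting material left, with the partner as before: it lengthens to 109 ms, which puts the rate at 0.637 of its value at 30% conversion. The reading at 21.7 s is 0.65.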